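| flask | starting material | reagent in the second phase | protic impurity | remark | time | volume of the second phase over the first |
|---|---|---|---|---|---|---|
| oak | 0.30 M | 0.44 M | 0.060 M | run made earlier |  |  |
| ash | 0.30 M | 0.69 M | 0.060 M | run made earlier |  |  |
| flask | 0.30 M | 0.315 M | 0.0600 M |  | 15 h | 2.0 |

| run | time / h | target / % | starting material / % |
|---|---|---|---|
| oak | 0.167 | 98 | 0 |
| oak | 0.417 | 99 | 2 |
| oak | 0.833 | 95 | 0 |
| oak | 2.00 | 91 | 1 |
| oak | 4.00 | 77 | 1 |
| oak | 8.00 | 69 | 0 |
| oak | 20.0 | 34 | 0 |
| ash | 0.167 | 100 | 2 |
| ash | 0.417 | 99 | 0 |
| ash | 0.833 | 93 | 2 |
| ash | 2.00 | 90 | 2 |
| ash | 4.00 | 83 | 1 |
| ash | 8.00 | 65 | 2 |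
| ash | 20.0 | 36 | 0 |

(standard deviation of a reading: 2 percentage points)

- in the second phase: reagent in the second phase; everything else is in the first
- charges count per volume of the first phase; a concentration in a rate is the amount of a species over the volume of its own phase; every rate counts per litre of the first phase
- the earlier runs were read with a standard deviation of 2 percentage points
- steps thought possible: reagent in the reaction phase <-> reagent in the second phase; starting material + reagent in the reaction phase -> target; target -> over-reaction product; reagent in the reaction phase <-> dormant form; reagent in the reaction phase + protic impurity -> quenched reagent
- the earlier runs hold the two phases in the same ratio of volumes as the flask asked about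

1. when, up to 15 h, the flask holds most target
2. the amount of target, in percent of the starting material charged, at that time
3. earliest time at which at least nineteen twentieths of that best amount are there
4. latest time at which they still are

1. Late in the oak run the target reads 34% at 20.0 h, against 98% at 0.167 h. Read from these two readings, that is a half-life of 13.0 h. This is far longer than the 0.167 h within which the target rose in the oak run, so for the flask I expect the height of the peak to depend mainly on how much starting material reacts.

2. So I ask for the end state. Once no reagent remains in any form, each unit charged has either made target or been quenched. Let c be the starting material charged, and let q be the quenched reagent formed. The margin m, the stoichiometric excess, is the reagent charged minus c, which for the flask is 0.0150 M. Whatever q exceeds m by stays behind as starting material, so the share left is (q − m)/c.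

3. The bench rule says that more than one equivalent of reagent finishes the starting material. The flask has 1.05 equivalents, so the rule promises none left.

4. The rule is safe while impurity over margin stays below one. That ratio is 0.429 in oak and 0.154 in ash, so neither run tests it. In the flask it is 4.00.

5. My reckoning is therefore a range. Between no quench and a complete one, the flask keeps from nothing to 15.0% of its starting material, and the target peaks between 85.0% and 100%, less a little decay.

6. The forecast expects “a quick rise, a slightly slower tail as reagent runs out”. It gives 83% at 0.35 h, with the window from 0.12 h to 1.3 h.

7. The flask gives 96.0% at 0.482 h, with the window from 0.196 h to 1.66 h.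

    reagent in the reaction phase ⇌ reagent in the second phase, rate k1*([reagent in the reaction phase] - [reagent in the second phase]/K1) per volume of the first phase (partition coefficient = 0.320, kL = 0.00320 s⁻¹)
    starting material + reagent in the reaction phase → target (k = 0.360 L mol⁻¹ s⁻¹)
    target → over-reaction product (k = 1.50 × 10⁻⁵ s⁻¹)
    reagent in the reaction phase ⇌ dormant form (K = 1.10, k = 0.0120 s⁻¹)
    reagent in the reaction phase + protic impurity → quenched reagent (k = 0.0230 L mol⁻¹ s⁻¹)

8. The forecast and the flask part on the height of the peak. At 15.0 h the flask holds 0.0168 M of quenched reagent, just above m, so (q − m)/c gives 0.591%, and the flask keeps 0.59% of its starting material. A neighbouring flask has 0.24 M of impurity and the same m. Its q at 15.0 h is 0.0369 M, so the reckoning gives 7.31%. That neighbour keeps 7.3% of its starting material, and its best amount of target is 90.5%.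

The earlier runs and the new flask were generated by integration with constants of no real substance.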